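**Plan**
Cuts: with an N-tosyl group added to the indole, the imide C=O groups at C2 and C5 are traced back to C2–H/C5–H of a 3,4-diarylpyrrole, and these to two CO2Me groups. The five-membered ring is then cut at C3–C4, N1–C2 and N1–C5.
Enabling feature: C3 and C4 of the maleimide ring each bear a heteroaryl ring (6-bromoindol-3-yl, 1-methylimidazol-5-yl). Each is therefore the benzylic and only enolisable carbon of an arylpyruvate, and C3–C4 is a bond between two enolate carbons.
Forward: the indole and imidazole rings are bought as carbaldehydes, and each is homologated by olefination and enamide hydrolysis to a methyl arylpyruvate.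
Iodine then joins the two benzylic carbons, and ammonia closes the pyrrole, the only ring built in the route, in the same flask.
Ester cleavage with protodecarboxylation, oxygenation of pyrrole C2/C5 to the imide, and detosylation finish the synthesis.
Stereochemistry: the target has no stereocentre. The Z-enamides and the sp3 centres of intermediates are transient and need no control.

Key step: step 6

Assumption: the two arylpyruvates are drawn as keto tautomers although they should exist largely as enols, and racemic or diastereomeric intermediates are written without configuration (tosyl = 4-methylbenzenesulfonyl).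

Step 1
Reactants: 1 6-bromo-1H-indole-3-carbaldehyde
Product: 2 6-bromo-1-tosyl-1H-indole-3-carbaldehyde
Conditions: NaH, TsCl, THF/DMF, 0 °C to rt
Reagents that add atoms: p-toluenesulfonyl chloride (TsCl), Cc1ccc(cc1)S(=O)(=O)Cl
Why: N-sulfonylation of the indolide anion is routine, and the tosyl group turns the vinylogous formamide into a normally electrophilic aldehyde and later shields the indole C2=C3 bond from iodine and singlet oxygen.

Step 2
Reactants: 2 6-bromo-1-tosyl-1H-indole-3-carbaldehyde; 3 methyl 2-[(tert-butoxycarbonyl)amino]-2-(dimethoxyphosphoryl)acetate (racemic)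
Product: 4 methyl (Z)-3-(6-bromo-1-tosyl-1H-indol-3-yl)-2-[(tert-butoxycarbonyl)amino]prop-2-enoate
Conditions: DBU, CH2Cl2, 0 °C to rt
Reagents that add atoms: none
Why: Horner–Wadsworth–Emmons olefination of N-acyl-α-phosphonoglycinates with N-protected indole-3-carbaldehydes is the standard entry to dehydrotryptophan esters and should give mainly the Z-enamide, whose geometry is lost in step 3.

Step 3
Reactants: 4 methyl (Z)-3-(6-bromo-1-tosyl-1H-indol-3-yl)-2-[(tert-butoxycarbonyl)amino]prop-2-enoate
Product: 6 methyl 3-(6-bromo-1-tosyl-1H-indol-3-yl)-2-oxopropanoate, via enamino ester 5 (not isolated)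
Conditions: TFA/CH2Cl2, rt; then H2O/THF, rt
Reagents that add atoms: water, O
Why: Acidolysis of the tert-butyl carbamate frees the primary enamine, which tautomerises to the α-imino ester and is hydrolysed to the α-keto ester (enamine hydrolysis), while sulfonamide, methyl ester and aryl bromide are inert to TFA.

Step 4
Reactants: 7 1-methyl-1H-imidazole-5-carbaldehyde; 3 methyl 2-[(tert-butoxycarbonyl)amino]-2-(dimethoxyphosphoryl)acetate (racemic)
Product: 8 methyl (Z)-2-[(tert-butoxycarbonyl)amino]-3-(1-methyl-1H-imidazol-5-yl)prop-2-enoate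
Conditions: DBU, CH2Cl2, 0 °C to rt
Reagents that add atoms: none
Why: The same Horner–Wadsworth–Emmons olefination is established for imidazolecarbaldehydes as a route to dehydrohistidine esters, and the N-methyl group leaves no acidic N–H to consume base.

Step 5
Reactants: 8 methyl (Z)-2-[(tert-butoxycarbonyl)amino]-3-(1-methyl-1H-imidazol-5-yl)prop-2-enoate
Product: 10 methyl 3-(1-methyl-1H-imidazol-5-yl)-2-oxopropanoate, via enamino ester 9 (not isolated)
Conditions: TFA/CH2Cl2, rt; then H2O/THF, 40 °C
Reagents that add atoms: water, O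
Why: Carbamate acidolysis followed by enamine hydrolysis should deliver the α-keto ester as in step 3, with gentle warming to offset the slower C-protonation next to the protonated imidazole.

Step 6
Reactants: 10 methyl 3-(1-methyl-1H-imidazol-5-yl)-2-oxopropanoate; 6 methyl 3-(6-bromo-1-tosyl-1H-indol-3-yl)-2-oxopropanoate; 11 ammonia
Product: 14 dimethyl 3-(6-bromo-1-tosyl-1H-indol-3-yl)-4-(1-methyl-1H-imidazol-5-yl)-1H-pyrrole-2,5-dicarboxylate, via iodo keto ester 12 (not isolated), via dioxoadipate 13 (not isolated)
Conditions: 10, LiN(SiMe3)2, THF, −78 °C, cannulated into I2 (1.0 equiv), THF, −78 °C; then enolate of 6 (LiN(SiMe3)2, THF, −78 °C), −78 to 0 °C; then NH3 (0.5 M in dioxane), AcOH, rt to 50 °C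
Reagents that add atoms: none
Why: LiN(SiMe3)2 turns each α-keto ester into its enolate, whose only nucleophilic carbon is the benzylic C3 because the ketone is flanked on its other side by the ester, and the enolate of 10, run into a full equivalent of I2, is converted completely into iodide 12 before any partner is present. The enolate of 6 then displaces iodide from 12 and forges the bond that becomes C3–C4 of the imide, giving the 3,4-diaryl-2,5-dioxoadipate 13 as a mixture of diastereomers whose two sp3 centres are erased on aromatisation, so that no stereocontrol is needed. Ammonia condenses with one ketone to an imine/enamine, its nitrogen adds 5-exo-trig to the second ketone, and loss of two molecules of water closes the pyrrole (Paal–Knorr). The closest known reaction type is the iodine-mediated oxidative dimerisation of arylpyruvate enolates followed by amine condensation to 3,4-diarylpyrrole-2,5-dicarboxylates, including the variant in which one arylpyruvate is halogenated first so that two different partners can be joined. The selectivity needed is cross- over homo-coupling, and it rests on the sequential inverse-addition protocol, on placing the halogen on the imidazolyl partner so that the carbon nucleophile (the enolate of 6) carries no competing basic nitrogen, and on the N-tosyl group, which removes the acidic indole N–H and shields the indole from iodine. Any symmetrical pyrroles that arise through iodine exchange differ from 14 in the number of basic imidazole rings and should be removable by acid extraction and chromatography.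

Step 7
Reactants: 14 dimethyl 3-(6-bromo-1-tosyl-1H-indol-3-yl)-4-(1-methyl-1H-imidazol-5-yl)-1H-pyrrole-2,5-dicarboxylate
Product: 17 6-bromo-3-[4-(1-methyl-1H-imidazol-5-yl)-1H-pyrrol-3-yl]-1-tosyl-1H-indole, via bis(trimethylstannyl) ester 15 (not isolated), via pyrrole diacid 16 (not isolated)
Conditions: Me3SnOH, ClCH2CH2Cl, 80 °C; evaporate; then TFA, 60 °C
Reagents that add atoms: none
Why: Me3SnOH cleaves methyl esters under nearly neutral conditions (tin-assisted ester hydrolysis) and should spare the N-tosyl group that hot hydroxide would remove, and pyrrole-2-carboxylic acids then lose CO2 in TFA by ipso-protonation at C2 and C5 (acid-mediated protodecarboxylation).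

Step 8
Reactants: 17 6-bromo-3-[4-(1-methyl-1H-imidazol-5-yl)-1H-pyrrol-3-yl]-1-tosyl-1H-indole
Product: 21 3-(6-bromo-1-tosyl-1H-indol-3-yl)-4-(1-methyl-1H-imidazol-5-yl)-1H-pyrrole-2,5-dione, via endoperoxide 18 (not isolated), via hydroxylactam 19 (not isolated), via isomeric hydroxylactam 20 (not isolated)
Conditions: CF3CO2H (1 equiv), O2, methylene blue (cat), visible light, CH2Cl2, −78 °C to rt; then MnO2, CH2Cl2, rt
Reagents that add atoms: dioxygen, O=O
Why: Dye-sensitised photooxygenation of 2,5-unsubstituted pyrroles is a [4+2] addition of singlet oxygen across C2/C5 followed by Kornblum–DeLaMare-type isomerisation to 5-hydroxy-3-pyrrolin-2-ones, both regioisomers of which MnO2 should oxidise to the same imide (allylic hemiaminal oxidation), and the pyrrole is the only reactive π-system because the imidazole is masked as its imidazolium salt and the indole is deactivated by the sulfonyl group.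

Step 9
Reactants: 21 3-(6-bromo-1-tosyl-1H-indol-3-yl)-4-(1-methyl-1H-imidazol-5-yl)-1H-pyrrole-2,5-dione
Product: 22 didemnimide D, 3-(6-bromo-1H-indol-3-yl)-4-(1-methyl-1H-imidazol-5-yl)-1H-pyrrole-2,5-dione
Conditions: LiOH, THF/H2O, rt
Reagents that add atoms: none
Why: Hydroxide attacks the sulfonyl sulfur and expels the indolide, a good leaving group here because it is conjugated with the imide (N-sulfonylindole hydrolysis), the maleimide is guarded against ring opening as its N-anion, and the absence of methanol avoids a methylating sulfonate ester.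

**Compound list**
1 | 6-bromo-1H-indole-3-carbaldehyde | O=Cc1c[nH]c2cc(Br)ccc12 | starting material
2 | 6-bromo-1-tosyl-1H-indole-3-carbaldehyde | O=Cc1cn(S(=O)(=O)c2ccc(C)cc2)c2cc(Br)ccc12 | intermediate
3 | methyl 2-[(tert-butoxycarbonyl)amino]-2-(dimethoxyphosphoryl)acetate (racemic) | COC(=O)C(NC(=O)OC(C)(C)C)P(=O)(OC)OC | starting material
4 | methyl (Z)-3-(6-bromo-1-tosyl-1H-indol-3-yl)-2-[(tert-butoxycarbonyl)amino]prop-2-enoate | COC(=O)/C(NC(=O)OC(C)(C)C)=C/c1cn(S(=O)(=O)c2ccc(C)cc2)c2cc(Br)ccc12 | intermediate
5 | methyl (Z)-2-amino-3-(6-bromo-1-tosyl-1H-indol-3-yl)prop-2-enoate (formed as its trifluoroacetate, not isolated) | COC(=O)/C(N)=C/c1cn(S(=O)(=O)c2ccc(C)cc2)c2cc(Br)ccc12 | intermediate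
6 | methyl 3-(6-bromo-1-tosyl-1H-indol-3-yl)-2-oxopropanoate | COC(=O)C(=O)Cc1cn(S(=O)(=O)c2ccc(C)cc2)c2cc(Br)ccc12 | intermediate
7 | 1-methyl-1H-imidazole-5-carbaldehyde | Cn1cncc1C=O | starting material
8 | methyl (Z)-2-[(tert-butoxycarbonyl)amino]-3-(1-methyl-1H-imidazol-5-yl)prop-2-enoate | COC(=O)/C(NC(=O)OC(C)(C)C)=C/c1cncn1C | intermediate
9 | methyl (Z)-2-amino-3-(1-methyl-1H-imidazol-5-yl)prop-2-enoate (formed as its trifluoroacetate, not isolated) | COC(=O)/C(N)=C/c1cncn1C | intermediate
10 | methyl 3-(1-methyl-1H-imidazol-5-yl)-2-oxopropanoate | COC(=O)C(=O)Cc1cncn1C | intermediate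
11 | ammonia | N | starting material
12 | methyl 3-iodo-3-(1-methyl-1H-imidazol-5-yl)-2-oxopropanoate (racemic, not isolated) | COC(=O)C(=O)C(I)c1cncn1C | intermediate
13 | dimethyl 3-(6-bromo-1-tosyl-1H-indol-3-yl)-4-(1-methyl-1H-imidazol-5-yl)-2,5-dioxohexanedioate (mixture of diastereomers, not isolated) | COC(=O)C(=O)C(c1cncn1C)C(C(=O)C(=O)OC)c1cn(S(=O)(=O)c2ccc(C)cc2)c2cc(Br)ccc12 | intermediate
14 | dimethyl 3-(6-bromo-1-tosyl-1H-indol-3-yl)-4-(1-methyl-1H-imidazol-5-yl)-1H-pyrrole-2,5-dicarboxylate | COC(=O)c1[nH]c(C(=O)OC)c(-c2cncn2C)c1-c1cn(S(=O)(=O)c2ccc(C)cc2)c2cc(Br)ccc12 | intermediate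
15 | bis(trimethylstannyl) 3-(6-bromo-1-tosyl-1H-indol-3-yl)-4-(1-methyl-1H-imidazol-5-yl)-1H-pyrrole-2,5-dicarboxylate (not isolated) | C[Sn](C)(C)OC(=O)c1[nH]c(C(=O)O[Sn](C)(C)C)c(-c2cncn2C)c1-c1cn(S(=O)(=O)c2ccc(C)cc2)c2cc(Br)ccc12 | intermediate
16 | 3-(6-bromo-1-tosyl-1H-indol-3-yl)-4-(1-methyl-1H-imidazol-5-yl)-1H-pyrrole-2,5-dicarboxylic acid (not isolated) | OC(=O)c1[nH]c(C(=O)O)c(-c2cncn2C)c1-c1cn(S(=O)(=O)c2ccc(C)cc2)c2cc(Br)ccc12 | intermediate
17 | 6-bromo-3-[4-(1-methyl-1H-imidazol-5-yl)-1H-pyrrol-3-yl]-1-tosyl-1H-indole | Cn1cncc1-c1c[nH]cc1-c1cn(S(=O)(=O)c2ccc(C)cc2)c2cc(Br)ccc12 | intermediate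
18 | 5-(6-bromo-1-tosyl-1H-indol-3-yl)-6-(1-methyl-1H-imidazol-5-yl)-2,3-dioxa-7-azabicyclo[2.2.1]hept-5-ene (racemic, not isolated) | O1OC2NC1C(c1cncn1C)=C2c1cn(S(=O)(=O)c2ccc(C)cc2)c2cc(Br)ccc12 | intermediate
19 | 3-(6-bromo-1-tosyl-1H-indol-3-yl)-5-hydroxy-4-(1-methyl-1H-imidazol-5-yl)-1,5-dihydro-2H-pyrrol-2-one (racemic, not isolated) | O=C1NC(O)C(c2cncn2C)=C1c1cn(S(=O)(=O)c2ccc(C)cc2)c2cc(Br)ccc12 | intermediate
20 | 4-(6-bromo-1-tosyl-1H-indol-3-yl)-5-hydroxy-3-(1-methyl-1H-imidazol-5-yl)-1,5-dihydro-2H-pyrrol-2-one (racemic, not isolated) | O=C1NC(O)C(c2cn(S(=O)(=O)c3ccc(C)cc3)c3cc(Br)ccc23)=C1c1cncn1C | intermediate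
21 | 3-(6-bromo-1-tosyl-1H-indol-3-yl)-4-(1-methyl-1H-imidazol-5-yl)-1H-pyrrole-2,5-dione | Cn1cncc1C1=C(c2cn(S(=O)(=O)c3ccc(C)cc3)c3cc(Br)ccc23)C(=O)NC1=O | intermediate
22 | didemnimide D, 3-(6-bromo-1H-indol-3-yl)-4-(1-methyl-1H-imidazol-5-yl)-1H-pyrrole-2,5-dione | Cn1cncc1C1=C(c2c[nH]c3cc(Br)ccc23)C(=O)NC1=O | target

Total step count: 9
Longest linear sequence: 7 steps (1, 2, 3, 6, 7, 8, 9)

**Steps most likely to fail**

Step 6. Three processes could erode cross-selectivity and mass balance: iodine exchange between the iodide and the incoming enolate, proton transfer between the partners, and self-quaternisation of the iodide at the imidazole nitrogen.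
The fallback inverts the roles and makes the electrophile in a separate operation. It sets out from 6. Bromination of the enol (Br2, CH2Cl2, 0 °C) should give the non-basic, storable methyl 3-bromo-3-(6-bromo-1-tosyl-1H-indol-3-yl)-2-oxopropanoate F1. This is added to the sodium enolate of 10 (NaH, THF, 0 °C) to give diketone 13. Ammonia then closes the ring as before, and the route is rejoined at 14.

Step 7. The two hindered, electron-rich pyrrole esters may hydrolyse sluggishly, or the tosyl group may be lost on prolonged heating.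
The fallback avoids ester cleavage altogether by coupling the free acids. It sets out from 6 and 10.
- The activated α-keto esters are hydrolysed in aqueous acid (3 M HCl, dioxane, reflux), which leaves the sulfonamide intact. This gives 3-(6-bromo-1-tosyl-1H-indol-3-yl)-2-oxopropanoic acid F2 and 3-(1-methyl-1H-imidazol-5-yl)-2-oxopropanoic acid F3. The latter is obtained as its hydrochloride and needs one more equivalent of base.
- The dilithio derivative of F3 (LiN(SiMe3)2, THF, −78 °C) is run into I2 to give 3-iodo-3-(1-methyl-1H-imidazol-5-yl)-2-oxopropanoic acid F4.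
- The dilithio derivative of F2 is then added to give 3-(6-bromo-1-tosyl-1H-indol-3-yl)-4-(1-methyl-1H-imidazol-5-yl)-2,5-dioxohexanedioic acid F5.
- Ammonia closes the ring directly to diacid 16, where the route is rejoined (TFA, 60 °C, to 17).

Step 8. The imidazole may be photooxidised if its protonation is incomplete, the electron-rich pyrrole may oligomerise, or the endoperoxide may break down unselectively.
The fallback introduces oxygen by electrophilic halogenation and hydrolysis instead of cycloaddition. It sets out from 17. NBS (2 equiv, THF, −78 °C) should brominate both free α-positions to give 6-bromo-3-[2,5-dibromo-4-(1-methyl-1H-imidazol-5-yl)-1H-pyrrol-3-yl]-1-tosyl-1H-indole F6. A third equivalent of NBS in aqueous MeCN containing TFA should attack C2 at the brominated carbon. Water then adds at C5, and hydrolysis of the carbon–bromine bonds gives imide 21, where the route is rejoined.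

**Further compounds**
F1 | step 6 | methyl 3-bromo-3-(6-bromo-1-tosyl-1H-indol-3-yl)-2-oxopropanoate (racemic) | COC(=O)C(=O)C(Br)c1cn(S(=O)(=O)c2ccc(C)cc2)c2cc(Br)ccc12
F2 | step 7 | 3-(6-bromo-1-tosyl-1H-indol-3-yl)-2-oxopropanoic acid | OC(=O)C(=O)Cc1cn(S(=O)(=O)c2ccc(C)cc2)c2cc(Br)ccc12
F3 | step 7 | 3-(1-methyl-1H-imidazol-5-yl)-2-oxopropanoic acid | OC(=O)C(=O)Cc1cncn1C
F4 | step 7 | 3-iodo-3-(1-methyl-1H-imidazol-5-yl)-2-oxopropanoic acid (racemic) | OC(=O)C(=O)C(I)c1cncn1C
F5 | step 7 | 3-(6-bromo-1-tosyl-1H-indol-3-yl)-4-(1-methyl-1H-imidazol-5-yl)-2,5-dioxohexanedioic acid (mixture of diastereomers) | OC(=O)C(=O)C(c1cncn1C)C(C(=O)C(=O)O)c1cn(S(=O)(=O)c2ccc(C)cc2)c2cc(Br)ccc12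
F6 | step 8 | 6-bromo-3-[2,5-dibromo-4-(1-methyl-1H-imidazol-5-yl)-1H-pyrrol-3-yl]-1-tosyl-1H-indole | Brc1[nH]c(Br)c(-c2cncn2C)c1-c1cn(S(=O)(=O)c2ccc(C)cc2)c2cc(Br)ccc12
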